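**Retrosynthetic overview**
1. Xestin B (18) ⇐ its 3R pair of C6 epimers 17: acid-catalysed peroxyketal epimerisation with chromatographic removal of the 6S epimer sorts C6.
2. 17 ⇐ C3–O bond: catalytic enantioselective 6-exo peroxy-Michael closure of the hydroperoxy ketal dienoate 16 (sets C3, closes the 1,2-dioxine); 16 ⇐ Wittig olefination (C2=C3) of the peroxy-lactol 14 through its open aldehyde form.
3. 14 ⇐ key step: oxidative ring expansion of the furan ring of 11 to the 3,6-dihydro-1,2-dioxine (NBS, then H2O2, then MeOH/H+); it installs O–O, the ring cis-alkene and the C6 methyl peroxyketal.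
4. 11 ⇐ two Li2CuCl4-catalysed Grignard couplings joining furan/1,6-dibromohexane, 1-bromo-6-chlorohexane and sorbyl acetate.
5. Ring order: the only ring (the 1,2-dioxine) is first made from the furan in step 5, opened to its aldehyde tautomer for step 6, and closed for good with C3 control in step 7.

Assumption: the facial sense of the squaramide catalyst in step 7 cannot be predicted with certainty; the pseudo-enantiomer (quinidine- or quinine-derived) that gives 3R is used. C6 is racemic from step 5 on and is sorted in step 8.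

**Step 1**
Reactants: 1 furan; 2 1,6-dibromohexane
Product: 4 2-(6-bromohexyl)furan, via 2-furyllithium 3 (not isolated)
Conditions: n-BuLi, THF, 0 °C; then 2 (3 equiv), −78 °C → rt
Reagents that add atoms: none
Why: α-Lithiation of furan followed by SN2 alkylation; the excess of 2 suppresses double alkylation.

**Step 2**
Reactants: 5 (2E,4E)-hexa-2,4-dien-1-ol
Product: 6 (2E,4E)-hexa-2,4-dien-1-yl acetate
Conditions: Ac2O, pyridine, DMAP (cat.), 0 °C → rt
Reagents that add atoms: acetic anhydride CC(=O)OC(C)=O
Why: Standard DMAP-catalysed O-acetylation that turns the allylic alcohol into the leaving group for step 3.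

**Step 3**
Reactants: 7 1-bromo-6-chlorohexane; 6 (2E,4E)-hexa-2,4-dien-1-yl acetate
Product: 9 (2E,4E)-12-chlorododeca-2,4-diene, via 6-chlorohexylmagnesium bromide 8 (not isolated)
Conditions: Mg, THF, 30 °C; then 6, Li2CuCl4 (2 mol %), THF, −20 → 0 °C
Reagents that add atoms: none
Why: Mg inserts selectively into the C–Br bond, and Kochi-type Li2CuCl4-catalysed coupling of the Grignard reagent with the dienyl acetate occurs at the acetate-bearing carbon with the E,E-diene retained (the classical route to E,E-dienyl pheromone chains).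

**Step 4**
Reactants: 9 (2E,4E)-12-chlorododeca-2,4-diene; 4 2-(6-bromohexyl)furan
Product: 11 2-[(14E,16E)-octadeca-14,16-dien-1-yl]furan, via dienylmagnesium chloride 10 (not isolated)
Conditions: Mg, THF, reflux; then 4, Li2CuCl4 (3 mol %), NMP, THF, 0 °C → rt
Reagents that add atoms: none
Why: Kochi–Tamura sp3–sp3 cross-coupling of a primary alkyl Grignard reagent with a primary alkyl bromide; furan and diene are inert to the Grignard reagent.

**Step 5**
Reactants: 11 2-[(14E,16E)-octadeca-14,16-dien-1-yl]furan
Product: 14 6-methoxy-6-[(14E,16E)-octadeca-14,16-dien-1-yl]-3,6-dihydro-1,2-dioxin-3-ol, via (2Z)-keto-enal 12 (not isolated), via dioxinediol 13 (not isolated)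
Conditions: NBS (1.0 equiv), NaHCO3, THF–H2O (5:1), −20 °C; then 50 % H2O2 (3 equiv), 0 °C; Et2O extraction, H2O wash; then MeOH (10 equiv), PPTS (5 mol %), CH2Cl2, 0 °C (telescoped, no purification)
Reagents that add atoms: hydrogen peroxide OO; methanol CO
Why: Achmatowicz-type oxidative ring expansion of the five-membered furan to the six-membered 1,2-dioxine by a stepwise polar sequence: bromination/hydrolysis at the most electron-rich π system (the furan, not the distal diene) gives the cis-keto-enal 12 (ketone oxygen from water, aldehyde oxygen from the furan), H2O2 bridges both carbonyls as the cyclic bis-hemiperketal 13 (as 1,4-dicarbonyls do), and the tertiary C6 hemiperketal is methylated faster than the secondary C3 one through the tertiary peroxycarbenium ion (as ketosides form faster than aldosides), which expels the water-derived hydroxyl; 14 is racemic at C6 and an anomeric mixture at C3.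

**Step 6**
Reactants: 14 6-methoxy-6-[(14E,16E)-octadeca-14,16-dien-1-yl]-3,6-dihydro-1,2-dioxin-3-ol
Product: 16 methyl (2E,4Z,20E,22E)-6-hydroperoxy-6-methoxytetracosa-2,4,20,22-tetraenoate, via hydroperoxy aldehyde 15 (not isolated)
Conditions: Ph3P=CHCO2Me (1.3 equiv), PhCO2H (10 mol %), CH2Cl2, 0 °C → rt
Reagents that add atoms: methyl (triphenylphosphoranylidene)acetate COC(=O)C=P(c1ccccc1)(c1ccccc1)c1ccccc1
Why: Lactol-type Wittig olefination through the ring-chain aldehyde tautomer 15; the stabilised ylide gives the 2E-enoate, the ring-derived 4Z geometry is kept, and without an amine base (benzoic acid buffers the ylide) the hydroperoxide does not yet add to the dienoate.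

**Step 7**
Reactants: 16 methyl (2E,4Z,20E,22E)-6-hydroperoxy-6-methoxytetracosa-2,4,20,22-tetraenoate
Product: 17 methyl 2-[(3R,6RS)-6-methoxy-6-[(14E,16E)-octadeca-14,16-dien-1-yl]-3,6-dihydro-1,2-dioxin-3-yl]acetate (3R pair of C6 epimers, about 1:1)
Conditions: 9-amino-9-deoxy-epi-quinidine or -epi-quinine 3,5-bis(trifluoromethyl)phenyl squaramide (10 mol %, the pseudo-enantiomer that gives 3R), PhMe, −30 °C; AcOH quench; short SiO2 plug (epimers kept together)
Reagents that add atoms: none
Why: Proposed new method: enantioselective 6-exo-trig peroxy-Michael ring closure of a hydroperoxy ketal onto an α,β-unsaturated ester; the quinuclidine deprotonates the hydroperoxide (pKa about 12), the squaramide N–H bonds bind the ester carbonyl, and the ammonium–peroxide ion pair delivers oxygen to one face of the 2E-enoate, after which the ammonium protonates the ester enolate before it can close to an epoxide; this sets C3 as R in both C6 antipodes, so racemic 16 gives the 3R pair of C6 epimers 17 (6S from (6S)-16, 6R from (6R)-16); the closest known reactions are the racemic Et2NH/CF3CH2OH peroxy-Michael cyclisation that builds 3-methoxy-1,2-dioxane-6-acetates and squaramide- or iminophosphorane-catalysed enantioselective intramolecular oxa-Michael additions of alcohols to enoates.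

**Step 8**
Reactants: 17 methyl 2-[(3R,6RS)-6-methoxy-6-[(14E,16E)-octadeca-14,16-dien-1-yl]-3,6-dihydro-1,2-dioxin-3-yl]acetate
Product: 18 methyl 2-[(3R,6S)-6-methoxy-6-[(14E,16E)-octadeca-14,16-dien-1-yl]-3,6-dihydro-1,2-dioxin-3-yl]acetate (xestin B)
Conditions: SiO2 (6S epimer collected); 6R fraction: PPTS (10 mol %), MeOH–CH2Cl2 (1:4), 0 °C → rt, NaHCO3 quench, SiO2; two recycles
Reagents that add atoms: methanol CO
Why: Acid-catalysed peroxyketal exchange (an anomerisation-type epimerisation): PPTS ionises the C6–OMe bond to the ring peroxycarbenium ion already used in step 5 and methanol re-adds to either face while C3 and the O–O bond stay untouched, so the unwanted 6R epimer is turned back into a 6S/6R mixture (expected between 1:1 and 1:2, since OMe can sit pseudoaxial in both epimers but the C3 side chain is then pseudoaxial in 18) from which 18 is removed by chromatography; C6 is thus set by separation combined with equilibrative recycling, which should lift the yield of 18 from 17 from 50 % to about 75–80 %.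

**Compound list**
1 | furan | c1ccoc1 | starting material
2 | 1,6-dibromohexane | BrCCCCCCBr | starting material
3 | 2-furyllithium | [Li]c1ccco1 | intermediate
4 | 2-(6-bromohexyl)furan | BrCCCCCCc1ccco1 | intermediate
5 | (2E,4E)-hexa-2,4-dien-1-ol (sorbyl alcohol) | C/C=C/C=C/CO | starting material
6 | (2E,4E)-hexa-2,4-dien-1-yl acetate | C/C=C/C=C/COC(C)=O | intermediate
7 | 1-bromo-6-chlorohexane | ClCCCCCCBr | starting material
8 | 6-chlorohexylmagnesium bromide | ClCCCCCC[Mg]Br | intermediate
9 | (2E,4E)-12-chlorododeca-2,4-diene | C/C=C/C=C/CCCCCCCCl | intermediate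
10 | [(8E,10E)-dodeca-8,10-dien-1-yl]magnesium chloride | C/C=C/C=C/CCCCCCC[Mg]Cl | intermediate
11 | 2-[(14E,16E)-octadeca-14,16-dien-1-yl]furan | C/C=C/C=C/CCCCCCCCCCCCCc1ccco1 | intermediate
12 | (2Z,18E,20E)-4-oxodocosa-2,18,20-trienal | C/C=C/C=C/CCCCCCCCCCCCCC(=O)/C=C\C=O | intermediate
13 | 6-[(14E,16E)-octadeca-14,16-dien-1-yl]-3,6-dihydro-1,2-dioxine-3,6-diol (racemic, diastereomer mixture) | C/C=C/C=C/CCCCCCCCCCCCCC1(O)C=CC(O)OO1 | intermediate
14 | 6-methoxy-6-[(14E,16E)-octadeca-14,16-dien-1-yl]-3,6-dihydro-1,2-dioxin-3-ol (racemic at C6, both C3 anomers) | C/C=C/C=C/CCCCCCCCCCCCCC1(OC)C=CC(O)OO1 | intermediate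
15 | (2Z,18E,20E)-4-hydroperoxy-4-methoxydocosa-2,18,20-trienal (racemic) | C/C=C/C=C/CCCCCCCCCCCCCC(OC)(OO)/C=C\C=O | intermediate
16 | methyl (2E,4Z,20E,22E)-6-hydroperoxy-6-methoxytetracosa-2,4,20,22-tetraenoate (racemic at C6) | C/C=C/C=C/CCCCCCCCCCCCCC(OC)(OO)/C=C\C=C\C(=O)OC | intermediate
17 | methyl 2-[(3R,6RS)-6-methoxy-6-[(14E,16E)-octadeca-14,16-dien-1-yl]-3,6-dihydro-1,2-dioxin-3-yl]acetate (3R fixed, about 1:1 mixture of the 6S and 6R epimers) | C/C=C/C=C/CCCCCCCCCCCCCC1(OC)C=C[C@@H](CC(=O)OC)OO1 | intermediate
18 | methyl 2-[(3R,6S)-6-methoxy-6-[(14E,16E)-octadeca-14,16-dien-1-yl]-3,6-dihydro-1,2-dioxin-3-yl]acetate (xestin B; side chain at C3 trans to OMe) | C/C=C/C=C/CCCCCCCCCCCCC[C@@]1(OC)C=C[C@@H](CC(=O)OC)OO1 | target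

**Step count and risks**

Total: 8 steps. Longest linear sequence: 7 steps (2, 3, 4, 5, 6, 7, 8).

Steps most likely to fail:

Step 7 (the new step). Risks:
- catalyst control at C3 may be eroded by the fixed C6 centre in one antipode of 16, which would lower the ee of 18;
- base-induced Kornblum–DeLaMare opening of the product at the C3–H;
- epoxide formation from the ester enolate.

Fallback with known chemistry, setting out from 16 and returning at 18: cyclise 16 with Et2NH in CF3CH2OH at rt, the established conditions for intramolecular peroxy-Michael additions of hydroperoxy ketals to enoates. This gives all four stereoisomers: 18, its enantiomer methyl 2-[(3S,6R)-6-methoxy-6-[(14E,16E)-octadeca-14,16-dien-1-yl]-3,6-dihydro-1,2-dioxin-3-yl]acetate F4, the cis isomer methyl 2-[(3R,6R)-6-methoxy-6-[(14E,16E)-octadeca-14,16-dien-1-yl]-3,6-dihydro-1,2-dioxin-3-yl]acetate F5 and its enantiomer methyl 2-[(3S,6S)-6-methoxy-6-[(14E,16E)-octadeca-14,16-dien-1-yl]-3,6-dihydro-1,2-dioxin-3-yl]acetate F6. Silica chromatography separates the trans pair from the cis pair, and preparative HPLC of the trans pair on a chiral stationary phase (amylose tris(3,5-dimethylphenylcarbamate)) delivers 18.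

Step 5 (ring expansion). Risks:
- bromination of the diene;
- H2O2 adducts other than the six-membered one;
- methylation at C3 as well as C6.

Fallback setting out from 11 and returning at 14: methylene-blue-sensitised photooxygenation in MeOH at −78 °C. The furan takes up singlet oxygen far faster than the acyclic E,E-diene, and methanolysis gives 5-hydroperoxy-2-methoxy-2-[(14E,16E)-octadeca-14,16-dien-1-yl]-2,5-dihydrofuran F1. PPTS in CH2Cl2 then isomerises F1 by transketalisation, the hydroperoxide oxygen replacing the ring oxygen at the ketal carbon, to the six-membered peroxy-lactol 14.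

Step 6 (Wittig next to a free hydroperoxide). Risks:
- attack of the ylide on the O–O bond;
- premature racemic cyclisation.

Fallback setting out from 11 and returning at 16, with the order reversed so that no phosphorus reagent meets a peroxide: NBS/NaHCO3 oxidation to 12 and Wittig olefination in the same flask give methyl (2E,4Z,20E,22E)-6-oxotetracosa-2,4,20,22-tetraenoate F2. HC(OMe)3/MeOH/PPTS converts it into methyl (2E,4Z,20E,22E)-6,6-dimethoxytetracosa-2,4,20,22-tetraenoate F3. Exchange of one methoxy group with anhydrous ethereal H2O2 and catalytic PPTS (the standard route from dimethyl ketals to α-methoxy hydroperoxides) gives 16.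

**Further compounds**
F1 | step 5 | 5-hydroperoxy-2-methoxy-2-[(14E,16E)-octadeca-14,16-dien-1-yl]-2,5-dihydrofuran (racemic, diastereomer mixture) | C/C=C/C=C/CCCCCCCCCCCCCC1(OC)C=CC(OO)O1
F2 | step 6 | methyl (2E,4Z,20E,22E)-6-oxotetracosa-2,4,20,22-tetraenoate | C/C=C/C=C/CCCCCCCCCCCCCC(=O)/C=C\C=C\C(=O)OC
F3 | step 6 | methyl (2E,4Z,20E,22E)-6,6-dimethoxytetracosa-2,4,20,22-tetraenoate | C/C=C/C=C/CCCCCCCCCCCCCC(OC)(OC)/C=C\C=C\C(=O)OC
F4 | step 7 | methyl 2-[(3S,6R)-6-methoxy-6-[(14E,16E)-octadeca-14,16-dien-1-yl]-3,6-dihydro-1,2-dioxin-3-yl]acetate (enantiomer of 18) | C/C=C/C=C/CCCCCCCCCCCCC[C@]1(OC)C=C[C@H](CC(=O)OC)OO1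
F5 | step 7 | methyl 2-[(3R,6R)-6-methoxy-6-[(14E,16E)-octadeca-14,16-dien-1-yl]-3,6-dihydro-1,2-dioxin-3-yl]acetate (C6 epimer of 18) | C/C=C/C=C/CCCCCCCCCCCCC[C@]1(OC)C=C[C@@H](CC(=O)OC)OO1
F6 | step 7 | methyl 2-[(3S,6S)-6-methoxy-6-[(14E,16E)-octadeca-14,16-dien-1-yl]-3,6-dihydro-1,2-dioxin-3-yl]acetate (enantiomer of F5) | C/C=C/C=C/CCCCCCCCCCCCC[C@@]1(OC)C=C[C@H](CC(=O)OC)OO1
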